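The ferulate ester is set aside, and the tetrahydrofuran core (O1, C2 syringyl, C3, C4, C5) is disconnected between C4 and the guaiacyl benzylic carbon C7'. The feature exploited is that C7' and the CH2O carbon C9 on C3 are cis: C7' is first attached to the C9 oxygen as a mixed acetal of a 2,3-trans γ-lactone, and the lactone silyl ketene acetal then adds to the derived oxocarbenium ion. This single operation forms C4–C7', closes a second, necessarily cis-fused ring and fixes C4. Hydrogenolysis later cuts the temporary C7'–O bond, leaving the guaiacylmethyl group and the C9 alcohol for a final Mitsunobu esterification.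

Key step: step 8

Remark on the chemistry: target locants (O1, C2–C5, C7' = guaiacyl benzylic carbon, C9 = CH2O carbon on C3) are used for all intermediates; "tosyloxy" means 4-methylbenzenesulfonyloxy; 3, 4 and 10 are taken as purchased; 15–17 are drawn with the guaiacyl group on the convex face, but either C7' epimer converges on 18.

Step 1
Reactants: 1 syringaldehyde
Product: 2 4-formyl-2,6-dimethoxyphenyl 4-methylbenzenesulfonate
Conditions: TsCl, Et3N, DMAP (cat.), CH2Cl2, 0 °C → rt
Reagents that add atoms: p-toluenesulfonyl chloride, Cc1ccc(cc1)S(=O)(=O)Cl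
Why: Sulfonylation of the phenol; the sulfonate is inert to all steps before step 12 and makes the syringyl ring electron-poor, which later shields the C2–O1 bond from ionisation and hydrogenolysis.

Step 2
Reactants: 3 (S)-4-benzyloxazolidin-2-one; 4 methyl 4-chloro-4-oxobutanoate
Product: 5 methyl 4-[(4S)-4-benzyl-2-oxooxazolidin-3-yl]-4-oxobutanoate
Conditions: n-BuLi, THF, −78 °C; then 4, −78 → 0 °C
Reagents that add atoms: none
Why: N-acylation of the lithiated oxazolidinone by the acid chloride, which is far more electrophilic than the methyl ester at the other chain end.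

Step 3
Reactants: 5 methyl 4-[(4S)-4-benzyl-2-oxooxazolidin-3-yl]-4-oxobutanoate; 2 4-formyl-2,6-dimethoxyphenyl 4-methylbenzenesulfonate
Product: 7 (4S)-4-benzyl-3-{[(2S,3S)-2-[3,5-dimethoxy-4-(tosyloxy)phenyl]-5-oxotetrahydrofuran-3-yl]carbonyl}oxazolidin-2-one (2,3-trans lactone), via syn-aldol adduct 6 (not isolated)
Conditions: Bu2BOTf, i-Pr2NEt, CH2Cl2, 0 °C; then 2, −78 → 0 °C; pH 7 buffer (NaH2PO4/Na2HPO4), MeOH, 30% H2O2, 0 °C; crude 6, TsOH·H2O (cat.), CH2Cl2, rt
Reagents that add atoms: none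
Why: Evans syn-aldol reaction: only the imide is enolised to the Z boron enolate, which adds to the aldehyde through a Zimmerman–Traxler chair on the face remote from the auxiliary benzyl group and should set both new centres (3S,4S in 6); acid-catalysed lactonisation of the 4-hydroxyl onto the methyl ester then turns the syn relationship into the 2,3-trans lactone (C2 and C3 of the target).

Step 4
Reactants: 7 (4S)-4-benzyl-3-{[(2S,3S)-2-[3,5-dimethoxy-4-(tosyloxy)phenyl]-5-oxotetrahydrofuran-3-yl]carbonyl}oxazolidin-2-one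
Product: 8 (2S,3S)-2-[3,5-dimethoxy-4-(tosyloxy)phenyl]-5-oxotetrahydrofuran-3-carboxylic acid
Conditions: LiOH, 30% H2O2, THF–H2O, 0 °C; aq. Na2SO3; aq. HCl to pH 2
Reagents that add atoms: hydrogen peroxide (as LiOOH), OO
Why: Hydroperoxide cleavage of the N-acyloxazolidinone at the exocyclic carbonyl; any lactone opened by hydroxide closes again on acidification, and the trans arrangement is also the more stable one, so C3 is not at risk.

Step 5
Reactants: 8 (2S,3S)-2-[3,5-dimethoxy-4-(tosyloxy)phenyl]-5-oxotetrahydrofuran-3-carboxylic acid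
Product: 9 (4R,5S)-5-[3,5-dimethoxy-4-(tosyloxy)phenyl]-4-(hydroxymethyl)dihydrofuran-2(3H)-one
Conditions: BH3·SMe2, THF, 0 °C → rt; MeOH
Reagents that add atoms: none
Why: Chemoselective borane reduction of a carboxylic acid (through its acyloxyborane) beside a lactone and an aryl sulfonate; no stereocentre is touched (the descriptor change is only a CIP priority effect).

Step 6
Reactants: 10 4-(benzyloxy)-3-methoxybenzaldehyde
Product: 11 1-(benzyloxy)-4-(dimethoxymethyl)-2-methoxybenzene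
Conditions: HC(OMe)3, MeOH, TsOH·H2O (cat.), rt; Et3N
Reagents that add atoms: trimethyl orthoformate, COC(OC)OC; methanol, CO
Why: Acid-catalysed acetalisation of the aldehyde, driven to completion by the orthoester.

Step 7
Reactants: 11 1-(benzyloxy)-4-(dimethoxymethyl)-2-methoxybenzene; 9 (4R,5S)-5-[3,5-dimethoxy-4-(tosyloxy)phenyl]-4-(hydroxymethyl)dihydrofuran-2(3H)-one
Product: 13 (4R,5S)-4-({[4-(benzyloxy)-3-methoxyphenyl](methoxy)methoxy}methyl)-5-[3,5-dimethoxy-4-(tosyloxy)phenyl]dihydrofuran-2(3H)-one (mixed methyl acetal; both epimers at the acetal carbon), via α-chloro ether 12 (not isolated)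
Conditions: 11, AcCl, ZnBr2 (cat.), CH2Cl2, 0 °C → rt; then 9, i-Pr2NEt, CH2Cl2, 0 °C → rt; chromatography on Et3N-deactivated silica
Reagents that add atoms: none
Why: O-alkylation of the primary alcohol by an α-chloro ether (the reaction type of methoxymethyl ether formation): acetyl chloride exchanges one methoxy group of 11 for chloride and the alcohol displaces it under amine base, so the tether oxygen is attached irreversibly and without acid that could scramble the acetal; the acetal stereocentre is irrelevant because it is planarised in step 8.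

Step 8
Reactants: 13 (4R,5S)-4-({[4-(benzyloxy)-3-methoxyphenyl](methoxy)methoxy}methyl)-5-[3,5-dimethoxy-4-(tosyloxy)phenyl]dihydrofuran-2(3H)-one
Product: 15 (3S,3aR,6S,6aS)-6-[4-(benzyloxy)-3-methoxyphenyl]-3-[3,5-dimethoxy-4-(tosyloxy)phenyl]tetrahydro-1H,3H-furo[3,4-c]furan-1-one (cis-fused; both aryl groups on the convex face), via silyl ketene acetal 14 (not isolated)
Conditions: LiN(i-Pr)2, Me3SiCl, THF, −78 °C; evaporate, pentane, filter, CH2Cl2; Me3SiOTf (0.2 equiv), −78 °C; aq. NaHCO3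
Reagents that add atoms: none
Why: LiN(i-Pr)2 removes a C4 proton of the lactone and Me3SiCl traps the enolate on oxygen as 14; in CH2Cl2, Me3SiOTf silylates the methoxy oxygen and expels Me3SiOMe to leave an aryl-stabilised oxocarbenium ion still bound to the C9 oxygen, C4 adds to it, and the silyl group returns to triflate so that the Lewis acid turns over. The closest known reaction type is the intramolecular Mukaiyama aldol-type addition of silyl ketene acetals to tethered benzylic acetals, which has been used to build 2,6-diaryl-3,7-dioxabicyclo[3.3.0]octanones. The new tetrahydrofuran ring (C3, C9, O, C7', C4) closes in a 5-(enolexo)-endo-trig mode, with the C4=C5 bond outside and the C7'=O+ bond inside the forming ring, a geometry that oxocarbenium ions accept. C4 is controlled by the tether, because a bicyclo[3.3.0] system can only be cis-fused and C7' must therefore arrive on the face of the ring that carries C9; C7' should place its aryl group on the convex face for steric reasons, and this centre later becomes CH2. The step needs ionisation at the guaiacyl acetal only, with loss of methoxide and not of the tether oxygen: the para-benzyloxy group stabilises that cation, methoxide is the smaller and more basic leaving group and a wrongly ionised pair can recombine, while the sulfonate and the acyl character of O1 keep the C2–O1 bond intact.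

Step 9
Reactants: 15 (3S,3aR,6S,6aS)-6-[4-(benzyloxy)-3-methoxyphenyl]-3-[3,5-dimethoxy-4-(tosyloxy)phenyl]tetrahydro-1H,3H-furo[3,4-c]furan-1-one
Product: 16 (3S,3aR,6S,6aS)-6-[4-(benzyloxy)-3-methoxyphenyl]-3-[3,5-dimethoxy-4-(tosyloxy)phenyl]tetrahydro-1H,3H-furo[3,4-c]furan-1-ol (lactol; both anomers)
Conditions: i-Bu2AlH, CH2Cl2, −78 °C; aq. KNa tartrate (KNaC4H4O6)
Reagents that add atoms: none
Why: Partial hydride reduction of a γ-lactone, stopped at the lactol because the aluminium hemiacetal is stable at −78 °C; the aryl sulfonate and the ethers are inert, and the new hemiacetal centre disappears in step 10.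

Step 10
Reactants: 16 (3S,3aR,6S,6aS)-6-[4-(benzyloxy)-3-methoxyphenyl]-3-[3,5-dimethoxy-4-(tosyloxy)phenyl]tetrahydro-1H,3H-furo[3,4-c]furan-1-ol
Product: 17 (1S,3aR,4S,6aR)-4-[4-(benzyloxy)-3-methoxyphenyl]-1-[3,5-dimethoxy-4-(tosyloxy)phenyl]tetrahydro-1H,3H-furo[3,4-c]furan
Conditions: Et3SiH, BF3·OEt2, CH2Cl2, −78 → −40 °C; aq. NaHCO3
Reagents that add atoms: none
Why: Ionic hydrogenation of a lactol: BF3 ionises the hemiacetal to a cyclic oxocarbenium ion that Et3SiH reduces to the C5 methylene; at this temperature the benzylic ethers are not ionised, least of all the one at the sulfonate-bearing C2.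

Step 11
Reactants: 17 (1S,3aR,4S,6aR)-4-[4-(benzyloxy)-3-methoxyphenyl]-1-[3,5-dimethoxy-4-(tosyloxy)phenyl]tetrahydro-1H,3H-furo[3,4-c]furan
Product: 18 4-[(2S,3R,4R)-4-(4-hydroxy-3-methoxybenzyl)-3-(hydroxymethyl)tetrahydrofuran-2-yl]-2,6-dimethoxyphenyl 4-methylbenzenesulfonate
Conditions: H2 (1 atm), 10% Pd/C, EtOAc–MeOH, rt, monitored
Reagents that add atoms: none
Why: Catalytic hydrogenolysis: the aryl benzyl ether goes first, and the C7'–O bond, now para to a free phenol, should be cleaved in preference to the C2–O1 bond that sits para to the sulfonate; C3 and C4 are not involved, so the 3,4-cis relationship made in step 8 is carried into the monocyclic product.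

Step 12
Reactants: 18 4-[(2S,3R,4R)-4-(4-hydroxy-3-methoxybenzyl)-3-(hydroxymethyl)tetrahydrofuran-2-yl]-2,6-dimethoxyphenyl 4-methylbenzenesulfonate
Product: 19 4-[(2S,3R,4R)-4-(4-hydroxy-3-methoxybenzyl)-3-(hydroxymethyl)tetrahydrofuran-2-yl]-2,6-dimethoxyphenol
Conditions: KOH, MeOH–H2O, 65 °C, argon; aq. HCl to pH 5
Reagents that add atoms: none
Why: Alkaline hydrolysis of an aryl sulfonate by attack of hydroxide at sulfur; the ring, the primary alcohol and the three stereocentres carry no acidic or electrophilic site and should be unaffected.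

Step 13
Reactants: 19 4-[(2S,3R,4R)-4-(4-hydroxy-3-methoxybenzyl)-3-(hydroxymethyl)tetrahydrofuran-2-yl]-2,6-dimethoxyphenol; 20 ferulic acid
Product: 21 [(2S,3R,4R)-2-(4-hydroxy-3,5-dimethoxyphenyl)-4-(4-hydroxy-3-methoxybenzyl)tetrahydrofuran-3-yl]methyl (E)-3-(4-hydroxy-3-methoxyphenyl)prop-2-enoate
Conditions: PPh3, DIAD, THF, 0 °C → rt
Reagents that add atoms: none
Why: Mitsunobu esterification: the carboxylic acid, far more acidic than the phenols, protonates the betaine and supplies the nucleophile, and only the primary C9 alcohol can form an alkoxyphosphonium ion open to SN2 attack, so the phenols should stay free; C9 is not a stereocentre and the E alkene is untouched.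

Compound list
1 | syringaldehyde (4-hydroxy-3,5-dimethoxybenzaldehyde) | COc1cc(C=O)cc(OC)c1O | starting material
2 | 4-formyl-2,6-dimethoxyphenyl 4-methylbenzenesulfonate | COc1cc(C=O)cc(OC)c1OS(=O)(=O)c1ccc(C)cc1 | intermediate
3 | (S)-4-benzyloxazolidin-2-one | O=C1N[C@@H](Cc2ccccc2)CO1 | starting material
4 | methyl 4-chloro-4-oxobutanoate | COC(=O)CCC(Cl)=O | starting material
5 | methyl 4-[(4S)-4-benzyl-2-oxooxazolidin-3-yl]-4-oxobutanoate | COC(=O)CCC(=O)N1[C@@H](Cc2ccccc2)COC1=O | intermediate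
6 | methyl (3S,4S)-3-{[(4S)-4-benzyl-2-oxooxazolidin-3-yl]carbonyl}-4-[3,5-dimethoxy-4-(tosyloxy)phenyl]-4-hydroxybutanoate (syn-aldol adduct) | O=C(N1[C@@H](Cc2ccccc2)COC1=O)[C@H]([C@H](O)c1cc(OC)c(OS(=O)(=O)c2ccc(C)cc2)c(OC)c1)CC(=O)OC | intermediate (not isolated)
7 | (4S)-4-benzyl-3-{[(2S,3S)-2-[3,5-dimethoxy-4-(tosyloxy)phenyl]-5-oxotetrahydrofuran-3-yl]carbonyl}oxazolidin-2-one | O=C([C@H]1CC(=O)O[C@@H]1c1cc(OC)c(OS(=O)(=O)c2ccc(C)cc2)c(OC)c1)N1[C@@H](Cc2ccccc2)COC1=O | intermediate
8 | (2S,3S)-2-[3,5-dimethoxy-4-(tosyloxy)phenyl]-5-oxotetrahydrofuran-3-carboxylic acid | OC(=O)[C@H]1CC(=O)O[C@@H]1c1cc(OC)c(OS(=O)(=O)c2ccc(C)cc2)c(OC)c1 | intermediate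
9 | (4R,5S)-5-[3,5-dimethoxy-4-(tosyloxy)phenyl]-4-(hydroxymethyl)dihydrofuran-2(3H)-one | OC[C@H]1CC(=O)O[C@@H]1c1cc(OC)c(OS(=O)(=O)c2ccc(C)cc2)c(OC)c1 | intermediate
10 | 4-(benzyloxy)-3-methoxybenzaldehyde (O-benzylvanillin) | COc1cc(C=O)ccc1OCc1ccccc1 | starting material
11 | 1-(benzyloxy)-4-(dimethoxymethyl)-2-methoxybenzene | COC(OC)c1ccc(OCc2ccccc2)c(OC)c1 | intermediate
12 | 1-(benzyloxy)-4-[chloro(methoxy)methyl]-2-methoxybenzene (α-chloro ether) | COC(Cl)c1ccc(OCc2ccccc2)c(OC)c1 | intermediate (not isolated)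
13 | (4R,5S)-4-({[4-(benzyloxy)-3-methoxyphenyl](methoxy)methoxy}methyl)-5-[3,5-dimethoxy-4-(tosyloxy)phenyl]dihydrofuran-2(3H)-one (epimers at the acetal carbon) | COC(OC[C@H]1CC(=O)O[C@@H]1c1cc(OC)c(OS(=O)(=O)c2ccc(C)cc2)c(OC)c1)c1ccc(OCc2ccccc2)c(OC)c1 | intermediate (key-step precursor)
14 | trimethyl{[(2S,3R)-3-({[4-(benzyloxy)-3-methoxyphenyl](methoxy)methoxy}methyl)-2-[3,5-dimethoxy-4-(tosyloxy)phenyl]-2,3-dihydrofuran-5-yl]oxy}silane (silyl ketene acetal) | COC(OC[C@H]1C=C(O[Si](C)(C)C)O[C@@H]1c1cc(OC)c(OS(=O)(=O)c2ccc(C)cc2)c(OC)c1)c1ccc(OCc2ccccc2)c(OC)c1 | intermediate (not isolated)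
15 | (3S,3aR,6S,6aS)-6-[4-(benzyloxy)-3-methoxyphenyl]-3-[3,5-dimethoxy-4-(tosyloxy)phenyl]tetrahydro-1H,3H-furo[3,4-c]furan-1-one | O=C1O[C@H](c2cc(OC)c(OS(=O)(=O)c3ccc(C)cc3)c(OC)c2)[C@H]2CO[C@H](c3ccc(OCc4ccccc4)c(OC)c3)[C@@H]12 | intermediate (key-step product)
16 | (3S,3aR,6S,6aS)-6-[4-(benzyloxy)-3-methoxyphenyl]-3-[3,5-dimethoxy-4-(tosyloxy)phenyl]tetrahydro-1H,3H-furo[3,4-c]furan-1-ol (both anomers) | OC1O[C@H](c2cc(OC)c(OS(=O)(=O)c3ccc(C)cc3)c(OC)c2)[C@H]2CO[C@H](c3ccc(OCc4ccccc4)c(OC)c3)[C@@H]12 | intermediate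
17 | (1S,3aR,4S,6aR)-4-[4-(benzyloxy)-3-methoxyphenyl]-1-[3,5-dimethoxy-4-(tosyloxy)phenyl]tetrahydro-1H,3H-furo[3,4-c]furan | C1O[C@H](c2cc(OC)c(OS(=O)(=O)c3ccc(C)cc3)c(OC)c2)[C@H]2CO[C@H](c3ccc(OCc4ccccc4)c(OC)c3)[C@@H]12 | intermediate
18 | 4-[(2S,3R,4R)-4-(4-hydroxy-3-methoxybenzyl)-3-(hydroxymethyl)tetrahydrofuran-2-yl]-2,6-dimethoxyphenyl 4-methylbenzenesulfonate | OC[C@H]1[C@@H](Cc2ccc(O)c(OC)c2)CO[C@@H]1c1cc(OC)c(OS(=O)(=O)c2ccc(C)cc2)c(OC)c1 | intermediate
19 | 4-[(2S,3R,4R)-4-(4-hydroxy-3-methoxybenzyl)-3-(hydroxymethyl)tetrahydrofuran-2-yl]-2,6-dimethoxyphenol | OC[C@H]1[C@@H](Cc2ccc(O)c(OC)c2)CO[C@@H]1c1cc(OC)c(O)c(OC)c1 | intermediate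
20 | ferulic acid ((E)-3-(4-hydroxy-3-methoxyphenyl)prop-2-enoic acid) | COc1cc(/C=C/C(=O)O)ccc1O | starting material
21 | [(2S,3R,4R)-2-(4-hydroxy-3,5-dimethoxyphenyl)-4-(4-hydroxy-3-methoxybenzyl)tetrahydrofuran-3-yl]methyl (E)-3-(4-hydroxy-3-methoxyphenyl)prop-2-enoate | COc1cc(/C=C/C(=O)OC[C@H]2[C@@H](Cc3ccc(O)c(OC)c3)CO[C@@H]2c2cc(OC)c(O)c(OC)c2)ccc1O | target

Total step count: 13. Longest linear sequence: 11 steps (1 → 2 → 7 → 8 → 9 → 13 → 15 → 16 → 17 → 18 → 19 → 21; steps 1, 3, 4, 5, 7, 8, 9, 10, 11, 12, 13).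

Steps most likely to fail

Step 8. What may go wrong: the mixed acetal ionises with loss of the tether oxygen instead of methoxide, so that C–C bond formation becomes intermolecular and loses its facial control, or the silyl ketene acetal is hydrolysed before it cyclises. The fallback sets out from 9 and comes back at 18; it gives up the tether and sets C4 by kinetic protonation. Alcohol 9 is benzylated with benzyl 2,2,2-trichloroacetimidate and catalytic TfOH to give (4R,5S)-4-[(benzyloxy)methyl]-5-[3,5-dimethoxy-4-(tosyloxy)phenyl]dihydrofuran-2(3H)-one F1. Aldehyde 10 is reduced with NaBH4 to [4-(benzyloxy)-3-methoxyphenyl]methanol F2, which PBr3 converts into 1-(benzyloxy)-4-(bromomethyl)-2-methoxybenzene F3. The lithium enolate of F1 (LiN(SiMe3)2, THF, −78 °C) should be alkylated by F3 on the face opposite the C3 arm to give the 3,4-trans lactone F4. Re-enolisation with LiN(i-Pr)2 and protonation at −78 °C by 2,6-di-tert-butylphenol, again from the face opposite the C3 arm, should invert C4 to give the 3,4-cis lactone F5. i-Bu2AlH then gives the lactol F6, Et3SiH with BF3·OEt2 gives the dibenzyl tetrahydrofuran F7, and H2 over Pd/C removes both benzyl groups to reach 18.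

Step 11. What may go wrong: over-reduction, meaning hydrogenolysis of the C2–O1 bond after the C7'–O bond, or stalling once the benzyl ether has gone. The fallback sets out from 17 and comes back at 18; it lets cation stability, not the catalyst surface, select the bond. Et3SiH and BF3·OEt2 in CH2Cl2 at −20 → 0 °C should ionise only the C7'–O bond (para-benzyloxy aryl) and reduce the cation, giving the O-benzyl tetrahydrofuran alcohol F8. Its aryl benzyl ether is then removed by a brief hydrogenolysis (H2, Pd/C, EtOAc) to give 18.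

Step 13. What may go wrong: competing O-alkylation of a phenol by the activated C9 alcohol, or incomplete esterification of the hindered primary alcohol. The fallback sets out from 19 and comes back at 21; it builds the ferulate in two bond-forming events and needs no activated alcohol. Triol 19 is heated with Meldrum's acid in toluene at 90 °C, where the acyl ketene should acylate the primary alcohol in preference to the phenols, to give the malonate half-ester F9. Knoevenagel–Doebner condensation of F9 with vanillin (pyridine, catalytic piperidine, 40 °C) with loss of CO2 should give the E ferulate 21.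

Further compounds
F1 | step 8 | (4R,5S)-4-[(benzyloxy)methyl]-5-[3,5-dimethoxy-4-(tosyloxy)phenyl]dihydrofuran-2(3H)-one | c1ccccc1COC[C@H]1CC(=O)O[C@@H]1c1cc(OC)c(OS(=O)(=O)c2ccc(C)cc2)c(OC)c1
F2 | step 8 | [4-(benzyloxy)-3-methoxyphenyl]methanol | COc1cc(CO)ccc1OCc1ccccc1
F3 | step 8 | 1-(benzyloxy)-4-(bromomethyl)-2-methoxybenzene | COc1cc(CBr)ccc1OCc1ccccc1
F4 | step 8 | (3S,4R,5S)-3-[4-(benzyloxy)-3-methoxybenzyl]-4-[(benzyloxy)methyl]-5-[3,5-dimethoxy-4-(tosyloxy)phenyl]dihydrofuran-2(3H)-one (3,4-trans lactone) | c1ccccc1COC[C@H]1[C@H](Cc2ccc(OCc3ccccc3)c(OC)c2)C(=O)O[C@@H]1c1cc(OC)c(OS(=O)(=O)c2ccc(C)cc2)c(OC)c1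
F5 | step 8 | (3R,4R,5S)-3-[4-(benzyloxy)-3-methoxybenzyl]-4-[(benzyloxy)methyl]-5-[3,5-dimethoxy-4-(tosyloxy)phenyl]dihydrofuran-2(3H)-one (3,4-cis lactone) | c1ccccc1COC[C@H]1[C@@H](Cc2ccc(OCc3ccccc3)c(OC)c2)C(=O)O[C@@H]1c1cc(OC)c(OS(=O)(=O)c2ccc(C)cc2)c(OC)c1
F6 | step 8 | (3R,4R,5S)-3-[4-(benzyloxy)-3-methoxybenzyl]-4-[(benzyloxy)methyl]-5-[3,5-dimethoxy-4-(tosyloxy)phenyl]tetrahydrofuran-2-ol (lactol; both anomers) | c1ccccc1COC[C@H]1[C@@H](Cc2ccc(OCc3ccccc3)c(OC)c2)C(O)O[C@@H]1c1cc(OC)c(OS(=O)(=O)c2ccc(C)cc2)c(OC)c1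
F7 | step 8 | 4-[(2S,3R,4R)-4-[4-(benzyloxy)-3-methoxybenzyl]-3-[(benzyloxy)methyl]tetrahydrofuran-2-yl]-2,6-dimethoxyphenyl 4-methylbenzenesulfonate | c1ccccc1COC[C@H]1[C@@H](Cc2ccc(OCc3ccccc3)c(OC)c2)CO[C@@H]1c1cc(OC)c(OS(=O)(=O)c2ccc(C)cc2)c(OC)c1
F8 | step 11 | 4-[(2S,3R,4R)-4-[4-(benzyloxy)-3-methoxybenzyl]-3-(hydroxymethyl)tetrahydrofuran-2-yl]-2,6-dimethoxyphenyl 4-methylbenzenesulfonate | OC[C@H]1[C@@H](Cc2ccc(OCc3ccccc3)c(OC)c2)CO[C@@H]1c1cc(OC)c(OS(=O)(=O)c2ccc(C)cc2)c(OC)c1
F9 | step 13 | 3-{[(2S,3R,4R)-2-(4-hydroxy-3,5-dimethoxyphenyl)-4-(4-hydroxy-3-methoxybenzyl)tetrahydrofuran-3-yl]methoxy}-3-oxopropanoic acid | OC(=O)CC(=O)OC[C@H]1[C@@H](Cc2ccc(O)c(OC)c2)CO[C@@H]1c1cc(OC)c(O)c(OC)c1
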